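The disconnection opens ring C of the bicyclo[3.2.1]octane (C8, C9, C11, C12, C13, C14; ent-kaurane numbering) back to a cyclobutanone (C11, C9, C8, C14) that is cis-fused to the spiro δ-lactone and carries a 2-methylenebut-3-enyl chain on C8. Rhodium-catalysed activation of the C11–C14 bond and insertion of the vinyl group C12=C13 expands the four-membered ring by two carbons to ring C and, in the same operation, closes ring D with its C16 exo-methylene and sets C13; C11 emerges as the ketone that becomes the 11-hydroxyl. The precursor arises from a titanocene-mediated epoxide–acrylate spirolactonisation, a head-to-tail [2+2] photocycloaddition with a ketene acetal, enolate propargylation and ene–yne metathesis with ethylene.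

Key step: step 14

Remark: ent-kaurane numbering is used throughout (C7 lactone carbonyl, C20 lactone CH2, C6 the CH2OH carbon, C17 the exo-methylene carbon); α is the face of C14 and C20, β the face of the C15–C16 bridge. Compounds 2–5 are racemates; for 3–5 the enantiomer that is carried forward is drawn.

Step 1
Reactants: 1 geraniol
Product: 2 (±)-α-cyclogeraniol
Conditions: FSO3H, 2-nitropropane, −78 °C; then Et3N
Reagents that add atoms: none
Why: proton-initiated cationic olefin cyclisation (6-endo attack of the 2,3-alkene on the C7 cation, then loss of a ring proton) should give the endocyclic α isomer with the CH2OH-bearing stereocentre (C5) racemic.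

Step 2
Reactants: 2 (±)-α-cyclogeraniol
Product: 3 (±)-cis-epoxy alcohol
Conditions: VO(acac)2 (3 mol %), t-BuOOH, toluene, 40 °C
Reagents that add atoms: tert-butyl hydroperoxide CC(C)(C)OO
Why: hydroxyl-directed vanadium-catalysed epoxidation of the homoallylic alcohol delivers oxygen to the alkene face syn to CH2OH, which sets the C1–O bond cis to C6.

Step 3
Reactants: 3 (±)-cis-epoxy alcohol
Product: 4 (±)-TBDPS ether of 3
Conditions: TBDPSCl, imidazole, DMF, rt
Reagents that add atoms: tert-butyl(chloro)diphenylsilane CC(C)(C)[Si](Cl)(c1ccccc1)c1ccccc1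
Why: silylation of the primary alcohol gives an acid-stable ether and leaves the epoxide untouched.

Step 4
Reactants: 4 (±)-TBDPS ether of 3
Product: 5 (±)-cis allylic alcohol
Conditions: LiNEt2 (from n-BuLi and Et2NH), Et2O–hexane, reflux
Reagents that add atoms: none
Why: base-induced epoxide-to-allylic-alcohol rearrangement (syn β-elimination) removes a proton of the C20 methyl group and breaks C10–O, so the C1–O stereocentre is kept and the exocyclic methylene forms; H-5 is anti to the epoxide oxygen and cannot be taken.

Step 5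
Reactants: 5 (±)-cis allylic alcohol
Product: 6 (1S,3R)-allylic alcohol
Conditions: Amano lipase PS, vinyl acetate, t-BuOMe, 30 °C, stopped near 52 % conversion
Reagents that add atoms: none
Why: lipase-catalysed kinetic resolution of a secondary alcohol; by the empirical size rule the (1R)-enantiomer (large group = the methylene-bearing C10 side) is acetylated and the (1S,3R)-alcohol should remain in high enantiomeric purity.

Step 6
Reactants: 6 (1S,3R)-allylic alcohol
Product: 7 bis-silyl ether
Conditions: TBSOTf, 2,6-lutidine, CH2Cl2, −78 → 0 °C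
Reagents that add atoms: tert-butyldimethylsilyl triflate CC(C)(C)[Si](C)(C)OS(=O)(=O)C(F)(F)F
Why: silylation of the hindered secondary alcohol protects C1–O for the enolate steps and can later be removed in the presence of the TBDPS ether.

Step 7
Reactants: 7 bis-silyl ether
Product: 8 spiro-epoxide
Conditions: mCPBA, NaHCO3, CH2Cl2, 0 °C
Reagents that add atoms: 3-chloroperbenzoic acid OOC(=O)c1cccc(Cl)c1
Why: Prilezhaev epoxidation of the only alkene, expected from the face away from the syn-axial C4 methyl group; the configuration at the epoxide carbon is of no consequence because C10 becomes a radical in step 8.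

Step 8
Reactants: 8 spiro-epoxide; 9 2,2,2-trifluoroethyl acrylate
Product: 10 spiro δ-lactone
Conditions: Cp2TiCl2 (30 mol %), Zn dust, 2,4,6-collidine hydrochloride, THF, rt
Reagents that add atoms: none
Why: titanocene-mediated reductive epoxide opening and Giese addition; trivalent titanium gives the tertiary C10 radical, which adds to 9 from the face away from the syn-axial C4 methyl group (C9 equatorial, trans to the C1 and C5 substituents; C20 axial), and the C20 alkoxide then closes the lactone with loss of trifluoroethanol.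

Step 9
Reactants: 10 spiro δ-lactone
Product: 12 Δ8(9)-unsaturated spirolactone, via selenide 11 (not isolated)
Conditions: LDA, THF, −78 °C; PhSeBr; then H2O2, pyridine, CH2Cl2, 0 °C → rt
Reagents that add atoms: none
Why: α-selenenylation of the lactone enolate and selenoxide syn-elimination, which can only run toward C9, should give the conjugated lactone.

Step 10
Reactants: 12 Δ8(9)-unsaturated spirolactone; 13 1,1-dimethoxyethene
Product: 14 cyclobutane dimethyl ketal
Conditions: hν (medium-pressure Hg lamp, Pyrex), acetone–MeCN, −20 °C, 13 in excess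
Reagents that add atoms: none
Why: sensitised enone–alkene [2+2] photocycloaddition; head-to-tail regiochemistry puts the acetal carbon (C11) on the β-carbon C9, and the alkene should add to the lactone face flanked by the C1 oxygen and not by the C5 CH2OSi arm (buttressed by the C4 gem-dimethyl group), which sets C9; the C8 configuration is immaterial because C8 is enolised in step 11.

Step 11
Reactants: 14 cyclobutane dimethyl ketal; 15 propargyl bromide
Product: 16 C8-propargyl lactone
Conditions: LDA, THF–DMPU, −78 °C; then 15, −78 → −20 °C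
Reagents that add atoms: none
Why: alkylation of the lactone enolate from the convex face of the bicyclo[4.2.0] system, opposite to the cyclobutane, keeps the 4/6 fusion cis and sets the C8 quaternary centre.

Step 12
Reactants: 16 C8-propargyl lactone; 17 ethylene
Product: 18 2-substituted buta-1,3-diene
Conditions: second-generation Grubbs catalyst (H2IMes)(PCy3)Cl2Ru=CHPh (5 mol %), ethylene (1 atm), toluene, 60 °C
Reagents that add atoms: none
Why: ene–yne cross-metathesis of the terminal alkyne with ethylene gives the 2-methylenebut-3-enyl chain (C15, C16=C17, C13=C12) without forming a stereocentre.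

Step 13
Reactants: 18 2-substituted buta-1,3-diene
Product: 19 cyclobutanone
Conditions: PPTS (0.2 equiv), acetone–H2O (10:1), 55 °C
Reagents that add atoms: water O
Why: mild acid hydrolysis of the dimethyl ketal should spare the hindered secondary TBS ether, the TBDPS ether and the diene.

Step 14
Reactants: 19 cyclobutanone
Product: 20 tetracyclic 11-ketone
Conditions: [Rh(cod)2]BF4 (10 mol %), dppp (12 mol %), m-xylene, 135 °C
Reagents that add atoms: none
Why: Monovalent rhodium inserts into the less hindered acyl–CH2 bond (C11–C14) of the cyclobutanone, the acyl–alkyl rhodacycle adds across the pendant terminal vinyl group (C14 to C13, Rh to C12), and C11–C12 reductive elimination releases the ketone. The closest known reaction type is the rhodium-catalysed intramolecular carboacylation ("cut and sew") of cyclobutanones bearing an alkene tethered at C3, which gives bridged bicyclic ketones. Ring D (C8–C14–C13–C16–C15) closes by 5-exo migratory insertion, and ring C (C8–C9–C11–C12–C13–C14) arises from the four-membered ring by insertion of C12 and C13, its last bond coming from reductive elimination of a seven-membered rhodacycle. The only new stereocentre, C13, is fixed by the bridge: the C15–C16 unit is anchored at C8 and can span ring C on one face only, while C8 and C9 are carried over unchanged from the cyclobutane. The step needs cleavage of C11–C14 and not C11–C9, secured by the CH2 terminus against the neopentylic CH terminus, and attack on the monosubstituted alkene, secured by the tether (attack on C16 or C17 would mean a four-membered ring or a 5-endo closure). Decarbonylation to a cyclopropane is the known side path, which the chelating phosphine and the fast intramolecular insertion should hold back.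

Step 15
Reactants: 20 tetracyclic 11-ketone
Product: 21 1-hydroxy 11-ketone
Conditions: CSA (cat.), MeOH–CH2Cl2, 0 °C → rt
Reagents that add atoms: none
Why: acid methanolysis removes the secondary TBS ether while the far more acid-stable primary TBDPS ether, the lactone and the alkene remain; the product may rest in part as its 1,11-hemiketal.

Step 16
Reactants: 21 1-hydroxy 11-ketone
Product: 22 1-acetate 11β-alcohol
Conditions: SmI2 (30 mol %), CH3CHO (6 equiv), THF, −10 °C
Reagents that add atoms: acetaldehyde CC=O
Why: Proposed new method: an Evans–Tishchenko reduction carried across a 1,4-hydroxy ketone; the samarium alkoxide of O1 adds to acetaldehyde and the hemiacetal C–H, held directly over the α face of the C11 carbonyl (O1 sits at the attack position of that face), transfers hydride so that C11 becomes the β (axial) alcohol and O1 leaves as the acetate in the same event; the closest known reaction is the Evans–Tishchenko reduction of β-hydroxy ketones to anti-1,3-diol monoesters, and the rigid 1,11 contact is what should allow the one-atom-longer hydride transfer.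

Step 17
Reactants: 22 1-acetate 11β-alcohol
Product: 23 15α-allylic alcohol
Conditions: SeO2 (0.5 equiv), t-BuOOH, CH2Cl2, rt
Reagents that add atoms: tert-butyl hydroperoxide CC(C)(C)OO
Why: selenium dioxide allylic oxidation (ene reaction, then [2,3]-sigmatropic shift) can only occur at C15 because C13 is a bridgehead; oxygen arrives from the exo face to give the 15α-alcohol, whose configuration is erased in step 18.

Step 18
Reactants: 23 15α-allylic alcohol
Product: 24 15-oxo-16-ene
Conditions: activated MnO2, CH2Cl2, rt
Reagents that add atoms: none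
Why: MnO2 oxidises only the allylic 15-hydroxyl, so the saturated, hindered 11β-hydroxyl is left alone.

Step 19
Reactants: 24 15-oxo-16-ene
Product: 25 15β-alcohol
Conditions: NaBH4, CeCl3·7H2O, MeOH, −40 °C
Reagents that add atoms: none
Why: Luche 1,2-reduction; hydride should add to C15 from the exo (C14-side) face because the endo face is covered by ring C and the 11β-hydroxyl, giving the 15β-alcohol without touching lactone or acetate.

Step 20
Reactants: 25 15β-alcohol
Product: 26 target CNP0210922.1
Conditions: HF·pyridine, pyridine, THF, 0 °C → rt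
Reagents that add atoms: none
Why: fluoride cleavage of the primary TBDPS ether under non-basic conditions, so the C1 acetate should neither migrate nor hydrolyse.

Compound list
1 | geraniol | CC(C)=CCC/C(C)=C/CO | starting material
2 | (±)-α-cyclogeraniol, (2,6,6-trimethylcyclohex-2-en-1-yl)methanol | CC1=CCCC(C)(C)C1CO | intermediate
3 | (±)-(1,3,3-trimethyl-7-oxabicyclo[4.1.0]heptan-2-yl)methanol, epoxide oxygen cis to CH2OH | C[C@]12O[C@H]1CCC(C)(C)[C@H]2CO | intermediate
4 | (±)-TBDPS ether of 3 | C[C@]12O[C@H]1CCC(C)(C)[C@H]2CO[Si](c1ccccc1)(c1ccccc1)C(C)(C)C | intermediate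
5 | (±)-cis-3-(TBDPS-oxymethyl)-4,4-dimethyl-2-methylidenecyclohexan-1-ol (OH cis to CH2OSi) | C=C1[C@@H](O)CCC(C)(C)[C@H]1CO[Si](c1ccccc1)(c1ccccc1)C(C)(C)C | intermediate
6 | (1S,3R)-3-(TBDPS-oxymethyl)-4,4-dimethyl-2-methylidenecyclohexan-1-ol, single enantiomer | C=C1[C@@H](O)CCC(C)(C)[C@H]1CO[Si](c1ccccc1)(c1ccccc1)C(C)(C)C | intermediate
7 | TBS ether of 6 (C1–OTBS, C6–OTBDPS) | C=C1[C@@H](O[Si](C)(C)C(C)(C)C)CCC(C)(C)[C@H]1CO[Si](c1ccccc1)(c1ccccc1)C(C)(C)C | intermediate
8 | spiro-epoxide of 7 (1-oxaspiro[2.5]octane; epoxide oxygen trans to the C1 and C5 substituents) | C1O[C@@]12[C@@H](O[Si](C)(C)C(C)(C)C)CCC(C)(C)[C@H]2CO[Si](c1ccccc1)(c1ccccc1)C(C)(C)C | intermediate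
9 | 2,2,2-trifluoroethyl acrylate | C=CC(=O)OCC(F)(F)F | starting material
10 | spiro δ-lactone (C7–C8–C9–C10–C20–O), C9 trans and C20 cis to C1–OTBS and C5–CH2OTBDPS | O=C1CC[C@]2(CO1)[C@@H](O[Si](C)(C)C(C)(C)C)CCC(C)(C)[C@H]2CO[Si](c1ccccc1)(c1ccccc1)C(C)(C)C | intermediate
11 | C8 phenylselanyl derivative of 10 (both C8 epimers) | O=C1C([Se]c3ccccc3)C[C@]2(CO1)[C@@H](O[Si](C)(C)C(C)(C)C)CCC(C)(C)[C@H]2CO[Si](c1ccccc1)(c1ccccc1)C(C)(C)C | intermediate
12 | Δ8(9)-unsaturated spirolactone | O=C1C=C[C@]2(CO1)[C@@H](O[Si](C)(C)C(C)(C)C)CCC(C)(C)[C@H]2CO[Si](c1ccccc1)(c1ccccc1)C(C)(C)C | intermediate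
13 | 1,1-dimethoxyethene | C=C(OC)OC | starting material
14 | cis-fused cyclobutane dimethyl ketal (C11 ketal carbon on C9, C14 on C8, cyclobutane on the lactone face of C1) | COC1(OC)C[C@@H]2C(=O)OC[C@@]3([C@H]12)[C@@H](O[Si](C)(C)C(C)(C)C)CCC(C)(C)[C@H]3CO[Si](c1ccccc1)(c1ccccc1)C(C)(C)C | intermediate
15 | propargyl bromide | C#CCBr | starting material
16 | C8-propargyl lactone (propargyl trans to the cyclobutane across the lactone ring) | COC1(OC)C[C@]2(CC#C)C(=O)OC[C@@]3([C@H]12)[C@@H](O[Si](C)(C)C(C)(C)C)CCC(C)(C)[C@H]3CO[Si](c1ccccc1)(c1ccccc1)C(C)(C)C | intermediate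
17 | ethylene | C=C | starting material
18 | C8-(2-methylenebut-3-enyl) lactone ketal | COC1(OC)C[C@]2(CC(=C)C=C)C(=O)OC[C@@]3([C@H]12)[C@@H](O[Si](C)(C)C(C)(C)C)CCC(C)(C)[C@H]3CO[Si](c1ccccc1)(c1ccccc1)C(C)(C)C | intermediate
19 | cyclobutanone (C11 ketone) with the dienyl chain on C8 | O=C1C[C@]2(CC(=C)C=C)C(=O)OC[C@@]3([C@H]12)[C@@H](O[Si](C)(C)C(C)(C)C)CCC(C)(C)[C@H]3CO[Si](c1ccccc1)(c1ccccc1)C(C)(C)C | intermediate
20 | 1-OTBS, 6-OTBDPS 6,7-seco-ent-kaur-16-en-11-one 7,20-olide | C=C1[C@@H]2CC(=O)[C@@H]3[C@](C2)(C(=O)OC[C@]32[C@@H](O[Si](C)(C)C(C)(C)C)CCC(C)(C)[C@H]2CO[Si](c2ccccc2)(c2ccccc2)C(C)(C)C)C1 | intermediate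
21 | 1α-hydroxy 11-ketone (6-OTBDPS) | C=C1[C@@H]2CC(=O)[C@@H]3[C@](C2)(C(=O)OC[C@]32[C@@H](O)CCC(C)(C)[C@H]2CO[Si](c2ccccc2)(c2ccccc2)C(C)(C)C)C1 | intermediate
22 | 1α-acetoxy 11β-alcohol (6-OTBDPS) | C=C1[C@@H]2C[C@H](O)[C@@H]3[C@](C2)(C(=O)OC[C@]32[C@@H](OC(C)=O)CCC(C)(C)[C@H]2CO[Si](c2ccccc2)(c2ccccc2)C(C)(C)C)C1 | intermediate
23 | 15α-hydroxy derivative of 22 | C=C1[C@@H]2C[C@H](O)[C@@H]3[C@](C2)(C(=O)OC[C@]32[C@@H](OC(C)=O)CCC(C)(C)[C@H]2CO[Si](c2ccccc2)(c2ccccc2)C(C)(C)C)[C@H]1O | intermediate
24 | 15-oxo-16-ene (11β-OH, 1α-OAc, 6-OTBDPS) | C=C1[C@@H]2C[C@H](O)[C@@H]3[C@](C2)(C(=O)OC[C@]32[C@@H](OC(C)=O)CCC(C)(C)[C@H]2CO[Si](c2ccccc2)(c2ccccc2)C(C)(C)C)C1=O | intermediate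
25 | 15β-alcohol, 6-O-TBDPS ether of the target | C=C1[C@@H]2C[C@H](O)[C@@H]3[C@](C2)(C(=O)OC[C@]32[C@@H](OC(C)=O)CCC(C)(C)[C@H]2CO[Si](c2ccccc2)(c2ccccc2)C(C)(C)C)[C@@H]1O | intermediate
26 | CNP0210922.1, (1S,5R,8S,9S,10R,11S,13S,15R)-1-acetoxy-6,11,15-trihydroxy-6,7-seco-ent-kaur-16-en-7,20-olide | C=C1[C@@H]2C[C@H](O)[C@@H]3[C@](C2)(C(=O)OC[C@]32[C@@H](OC(C)=O)CCC(C)(C)[C@H]2CO)[C@@H]1O | target

Total step count: 20. Longest linear sequence: 20 steps (1 → 26).

Steps most likely to fail

1. Step 16. The hydride transfer across the 1,4-relationship may be too slow against Tishchenko dimerisation of acetaldehyde, or the substrate may stay locked as its 1,11-hemiketal. The fallback sets out from 21 and uses known chemistry. A Saksena–Evans reduction (Me4NBH(OAc)3, MeCN–AcOH, −20 °C) delivers hydride from the boron bound to O1 to the α face of C11 and should give the 1α,11β-diol F1. Acetylation with one equivalent of Ac2O in pyridine at 0 °C should then take the equatorial C1 hydroxyl and not the axial 11β-hydroxyl under the C15–C16 bridge, which returns to the route at 22.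

2. Step 14. The conjugated diene may chelate rhodium or react through allyl-rhodium pathways, and decarbonylation may compete. The fallback sets out from 14 and uses an isolated terminal alkene. Acylation of the enolate of 14 (LDA, then but-3-enoyl chloride) should give the C8 but-3-enoyl ketal lactone F2, and PPTS in wet acetone the keto cyclobutanone F3. The same rhodium conditions should then insert the vinyl group and give the tetracyclic 11,15-diketone F4 with C16 as CH2. CSA in methanol should give the C1 alcohol F5, and the chemistry of step 16 (or its fallback) the 1-acetate 11β-alcohol 15-ketone F6. α-Methylenation of the only ketone (paraformaldehyde, i-Pr2NH·TFA, THF, reflux) comes back to the route at 24.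

3. Step 10. Facial selectivity on the lactone alkene may be poor, since both faces are flanked by equatorial groups of ring A. The fallback sets out from 12 and moves the cycloaddition to the free carbinol. CSA in methanol should give the C1 alcohol F7. Irradiation with 13 in benzene with acetophenone as sensitiser, where the small hydroxyl can also guide the ketene acetal by hydrogen bonding, should give the hydroxy cyclobutane ketal F8. TBSOTf and 2,6-lutidine then return to the route at 14.

Further compounds
F1 | step 16 | 1α,11β-diol (6-OTBDPS, 16-ene) | C=C1[C@@H]2C[C@H](O)[C@@H]3[C@](C2)(C(=O)OC[C@]32[C@@H](O)CCC(C)(C)[C@H]2CO[Si](c2ccccc2)(c2ccccc2)C(C)(C)C)C1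
F2 | step 14 | C8 but-3-enoyl ketal lactone | COC1(OC)C[C@]2(C(=O)CC=C)C(=O)OC[C@@]3([C@H]12)[C@@H](O[Si](C)(C)C(C)(C)C)CCC(C)(C)[C@H]3CO[Si](c1ccccc1)(c1ccccc1)C(C)(C)C
F3 | step 14 | keto cyclobutanone | O=C1C[C@]2(C(=O)CC=C)C(=O)OC[C@@]3([C@H]12)[C@@H](O[Si](C)(C)C(C)(C)C)CCC(C)(C)[C@H]3CO[Si](c1ccccc1)(c1ccccc1)C(C)(C)C
F4 | step 14 | tetracyclic 11,15-diketone (1-OTBS, 6-OTBDPS) | C1[C@@H]2CC(=O)[C@@H]3[C@](C2)(C(=O)OC[C@]32[C@@H](O[Si](C)(C)C(C)(C)C)CCC(C)(C)[C@H]2CO[Si](c2ccccc2)(c2ccccc2)C(C)(C)C)C1=O
F5 | step 14 | C1 alcohol of F4 | C1[C@@H]2CC(=O)[C@@H]3[C@](C2)(C(=O)OC[C@]32[C@@H](O)CCC(C)(C)[C@H]2CO[Si](c2ccccc2)(c2ccccc2)C(C)(C)C)C1=O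
F6 | step 14 | 1-acetate 11β-alcohol 15-ketone | C1[C@@H]2C[C@H](O)[C@@H]3[C@](C2)(C(=O)OC[C@]32[C@@H](OC(C)=O)CCC(C)(C)[C@H]2CO[Si](c2ccccc2)(c2ccccc2)C(C)(C)C)C1=O
F7 | step 10 | C1 alcohol of 12 | O=C1C=C[C@]2(CO1)[C@@H](O)CCC(C)(C)[C@H]2CO[Si](c1ccccc1)(c1ccccc1)C(C)(C)C
F8 | step 10 | hydroxy cyclobutane ketal | COC1(OC)C[C@@H]2C(=O)OC[C@@]3([C@H]12)[C@@H](O)CCC(C)(C)[C@H]3CO[Si](c1ccccc1)(c1ccccc1)C(C)(C)C
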